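Impurity outweighs free catalyst in the ash flask, and we start from that comparison, not from your hunch of a balance. You asked for a quick number on ash, the flask below, followed so far:

common to all: substrate 35 mM; free catalyst 3.5 mM; impurity 4.5 mM

| flask | partner | temperature | remark | time |
|---|---|---|---|---|
| ash | 70 mM | 35 °C | the very flask that is asked about, followed so far |  |
| elm | 70 mM | 41 °C | run made earlier |  |
| flask | 70.0 mM | 35 °C |  | 15 min |

| run | time / min | product / % | substrate / % |
|---|---|---|---|
| ash | 1.00 | 41 | 43 |
| ash | 3.00 | 59 | 28 |
| ash | 6.00 | 57 | 31 |
| ash | 8.00 | 58 | 31 |
| ash | 12.0 | 56 | 31 |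
| elm | 1.00 | 49 | 43 |
| elm | 3.00 | 57 | 32 |
| elm | 6.00 | 57 | 34 |
| elm | 8.00 | 59 | 32 |
| elm | 12.0 | 56 | 31 |

(standard deviation of a reading: 2 percentage points)

- Saturday's: at 15 min take out 90% of the product then present, then wait 15 min
- Tuesday's: at 15 min raise the temperature by 15 K, then wait 15 min
- Wednesday's: at 15 min add free catalyst, 100% of the amount charged, then wait 15 min
- Monday's: at 15 min add partner, 50.0% of the amount charged, then wait 15 min
- Sunday's: change nothing and wait 15 min more

1. product, in percent of the substrate first charged, at 15 min
2. the option that brings most further product ("none" if no option brings more than 2 percentage points) (Saturday's / Tuesday's / Wednesday's / Monday's / Sunday's / none)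
3. product present, with what was taken out counted in, in percent of the substrate first charged, after Tuesday's
4. product present, with what was taken out counted in, in percent of the substrate first charged, after Sunday's

- what is taken out of product is counted as made
- additions bring no volume worth counting

The ash readings hold flat near 57.5% product from 3.00 min, and the warmer elm run reads much the same, 57.2%. In ash that product has taken 0.288 of the partner charge, and substrate still reads 31%.

Our reckoning treats the stop as a catalyst with a finite life. Suppose free catalyst either takes substrate and comes back, or takes impurity and is lost, one for one. The catalyst charge is 0.778 of the impurity charge, so impurity should end at 0.222 of its charge, a fall of 0.654 decades. If each capture is first order in free catalyst and first order in what it captures, that catalyst cancels, and the two logarithms fall in a fixed ratio. The pool, meaning all substrate not yet product, falls 0.372 decades in ash, which counts the gap in the readings as substrate that can return. Decades of pool lost per decade of impurity lost is our selectivity factor, 0.569.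

So we commit to 57.5% now, and to no gain from waiting or from Tuesday's heat. By this reckoning, Wednesday's fresh catalyst meets impurity worth 0.286 of that addition, so we expect a gain near 42 percentage points and name Wednesday's.

The forecast gives 57.5% now, 57% after Tuesday's and 57.5% after Sunday's, but names Saturday's, about 17 points, holding that “This looks like an equilibrium with little heat of reaction”. We part from it on the best option.

The flask gives 59.8% now, 59.8% after Tuesday's and 59.8% after Sunday's; Wednesday's brings 40 points, Saturday's 0 points.

    free catalyst + impurity → spent catalyst (k = 160 M⁻¹ s⁻¹, Ea = 51.0 kJ mol⁻¹)
    substrate + free catalyst ⇌ catalyst intermediate A (K = 390 M⁻¹, k = 130 M⁻¹ s⁻¹, Ea = 36.0 kJ mol⁻¹, ΔH = −41.0 kJ mol⁻¹)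
    substrate ⇌ dormant form (K = 0.400, k = 0.0150 s⁻¹, Ea = 93.0 kJ mol⁻¹, ΔH = −38.0 kJ mol⁻¹)
    catalyst intermediate B → free catalyst + product (k = 0.150 s⁻¹, Ea = 72.0 kJ mol⁻¹)
    partner + catalyst intermediate A → catalyst intermediate B (k = 200 M⁻¹ s⁻¹, Ea = 43.0 kJ mol⁻¹)
    (constants at 35 °C)

In this flask, free catalyst starts out going into catalyst intermediate A 6.3 times as fast as into spent catalyst, forward step alone, yet spent catalyst stands at >99.9% of the catalyst charge after 15.0 min with impurity at 22.2% of its charge, and the factor read from ash, applied to that share as the power 0.569, reckons 57.5% as product, where this flask stands at 59.8%. For the neighbour charged with 18 mM of impurity, the same catalyst charge reckons to 0.806 of the impurity left, so the factor gives 11.6% product, and that neighbour stands at 14.4%.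

The earlier runs and the new flask are calculated for substances that don't exist.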